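**Retrosynthetic overview**

1. Ring A is disconnected as a formal [4+2] union of tert-butyl methacrylate (C3=C4 carrying C18 and C19) with a ring B keto-aldehyde: C2–C3 by ketyl–olefin coupling, C4–C5 by samarium-enolate aldol closure. Ring B is built first, ring A second.
2. Enabling feature: C2 (aldehyde on the C10 side arm) and C5 (ketone in ring B) are two carbonyl carbons in a 1,4-relationship across C1–C10. Two electrons turn C2 into a nucleophile, and the α-carbon of the acceptor (C4) then reaches the C5 carbonyl through a six-membered transition state.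
3. Ring B: copper-catalysed asymmetric conjugate addition of the C11–C16 zinc reagent (C13 from methyl hydrogen (R)-3-methylglutarate) to 4,4-dimethoxycyclohexa-2,5-dienone sets C9; two enolate alkylations set the quaternary C10.
4. After the key step: the C5 hydroxyl is eliminated and the C5=C6 alkene is moved into conjugation with the unveiled C8 ketone (trans ring fusion). A C7=C8 enol triflate and Negishi methylation give the alkene; C2 is set by equilibrating transfer hydrogenation; C19 and C15 are adjusted by reduction, selective oxidation and acetylation.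

Key step: step 8

Remark: carbons are numbered as in labdanes (C1–C10 decalin, C11–C16 side chain, C17 on C8, C18/C19 on C4, C20 on C10); the target is read as the (2S,4R,5S,9R,10S,13R) isomer, and compounds 1, 4 and 11 are taken as commercial.

**Route**

Step 1
Reactants: 1 methyl hydrogen (R)-3-methylglutarate
Product: 2 methyl (3R)-5-hydroxy-3-methylpentanoate
Conditions: BH3·SMe2, THF, 0 °C to rt; MeOH, then aqueous work-up
Reagents that add atoms: none
Why: Borane reduces the free carboxylic acid much faster than the ester (chemoselective borane reduction), and no bond to the C13 stereocenter is touched.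

Step 2
Reactants: 2 methyl (3R)-5-hydroxy-3-methylpentanoate
Product: 3 methyl (3S)-5-iodo-3-methylpentanoate
Conditions: I2, PPh3, imidazole, CH2Cl2, 0 °C
Reagents that add atoms: iodine (II)
Why: Appel-type iodination of the primary alcohol, used at once so that the hydroxy ester cannot lactonise; the descriptor changes only because of the priority rules.

Step 3
Reactants: 3 methyl (3S)-5-iodo-3-methylpentanoate; 4 4,4-dimethoxycyclohexa-2,5-dien-1-one
Product: 6 methyl (3R)-5-[(1S)-6,6-dimethoxy-3-oxocyclohex-4-en-1-yl]-3-methylpentanoate, via dialkylzinc 5 (not isolated)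
Conditions: Et2Zn, CuI (cat.), neat, 50 °C, then evacuate; Cu(OTf)2 (cat.), BINOL/bis(1-phenylethyl)amine phosphoramidite (cat., the enantiomer that gives the (1S) adduct), toluene, −25 °C; aq. NH4Cl
Reagents that add atoms: none
Why: Iodine–zinc exchange gives an ester-tolerant dialkylzinc, and copper/phosphoramidite-catalysed asymmetric conjugate addition of dialkylzincs to this quinone monoketal should add the chain to one of the two homotopic enone arms, the ligand setting C9 and the second enone remaining as a blocking group.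

Step 4
Reactants: 6 methyl (3R)-5-[(1S)-6,6-dimethoxy-3-oxocyclohex-4-en-1-yl]-3-methylpentanoate
Product: 7 methyl (3R)-5-[(1S)-6,6-dimethoxy-2-methyl-3-oxocyclohex-4-en-1-yl]-3-methylpentanoate (both C10 epimers)
Conditions: LiN(iPr)2, THF, −78 °C; MeI, −78 to 0 °C
Reagents that add atoms: iodomethane (CI)
Why: The cross-conjugated lithium enolate can form only at C10 (the other α-position is vinylic and the ketone is far more acidic than the ester), and its C-methylation is a standard enolate alkylation whose configuration is erased in step 5.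

Step 5
Reactants: 7 methyl (3R)-5-[(1S)-6,6-dimethoxy-2-methyl-3-oxocyclohex-4-en-1-yl]-3-methylpentanoate
Product: 8 methyl (3R)-5-[(1S,2S)-6,6-dimethoxy-2-methyl-3-oxo-2-(prop-2-en-1-yl)cyclohex-4-en-1-yl]-3-methylpentanoate (ring methyl cis to the side chain)
Conditions: LiN(iPr)2, THF/DMPU, −78 °C; allyl bromide, −78 to −20 °C
Reagents that add atoms: allyl bromide (C=CCBr)
Why: Second α-alkylation of the same enolate, in which the electrophile should enter anti to the neighbouring C9 side chain, so that the allyl group (C1–C2 precursor) ends trans and the C10 methyl cis to the side chain.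

Step 6
Reactants: 8 methyl (3R)-5-[(1S,2S)-6,6-dimethoxy-2-methyl-3-oxo-2-(prop-2-en-1-yl)cyclohex-4-en-1-yl]-3-methylpentanoate
Product: 9 methyl (3R)-5-[(1S,2S)-6,6-dimethoxy-2-methyl-3-oxo-2-(prop-2-en-1-yl)cyclohexyl]-3-methylpentanoate
Conditions: Li[HB(s-Bu)3], THF, −78 °C; aq. NH4Cl
Reagents that add atoms: none
Why: Conjugate (1,4) reduction of a β-unsubstituted cyclohexenone by the bulky trialkylborohydride, 1,2-attack at the neopentyl carbonyl being disfavoured and the allyl group and ester being inert at −78 °C.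

Step 7
Reactants: 9 methyl (3R)-5-[(1S,2S)-6,6-dimethoxy-2-methyl-3-oxo-2-(prop-2-en-1-yl)cyclohexyl]-3-methylpentanoate
Product: 10 methyl (3R)-5-[(1S,2S)-6,6-dimethoxy-2-methyl-3-oxo-2-(2-oxoethyl)cyclohexyl]-3-methylpentanoate
Conditions: O3, CH2Cl2/MeOH, −78 °C; Me2S
Reagents that add atoms: ozone ([O-][O+]=O)
Why: Ozonolysis with reductive work-up cleaves the only alkene and gives the C2 aldehyde.

Step 8
Reactants: 10 methyl (3R)-5-[(1S,2S)-6,6-dimethoxy-2-methyl-3-oxo-2-(2-oxoethyl)cyclohexyl]-3-methylpentanoate; 11 tert-butyl methacrylate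
Product: 13 tert-butyl 2,5-dihydroxy-8,8-dimethoxy-4,10-dimethyl-9-[(3R)-5-methoxy-3-methyl-5-oxopentyl]decalin-4-carboxylate (labdane numbering; C4 ester and C5 hydroxyl and C10 methyl and C9 side chain all cis; both C2 epimers), via samarium enolate 12 (not isolated)
Conditions: SmI2 (2.5 equiv), 11 (5 equiv), THF, −78 to 0 °C, no proton source; aq. NH4Cl
Reagents that add atoms: none
Why: Proposed new method: SmI2 should reduce the aldehyde of 10 to a ketyl radical that adds to the β-carbon of 11 (C2–C3, a union of two electrophilic carbons made possible by the radical), a second electron gives the trivalent samarium ester enolate 12, and this closes on the C5 ketone by intramolecular aldol addition (C4–C5). The closest known reaction types are the SmI2-mediated aldehyde/acrylate ketyl–olefin coupling and SmI2 radical-addition/aldol cascades in which the samarium enolate left by the radical step is trapped by a carbonyl group; the new element is their intermolecular/intramolecular combination into a six-membered ring. Ring A closes in the 6-(enolexo)-exo-trig mode. C4 should be set in a closed chair transition state in which samarium bridges the enolate oxygen and the ketone oxygen, so that the ester carbon ends cis to the new C5 oxygen and to the C10 methyl group and the C4 methyl takes the other position; the C5 carbinol (cis ring fusion) is removed in step 10 and the uncontrolled C2 carbinol is corrected in steps 9 and 11. The step needs reduction of the aldehyde in preference to the ketone, intermolecular addition faster than pinacol coupling, and an enolate that lives until ring closure: these are secured by the easier reduction of aldehydes and the hindered α-quaternary ketone, by the excess of 11, and by the absence of a proton source. The tert-butyl ester keeps the C2 alkoxide from lactonising.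

Step 9
Reactants: 13 tert-butyl 2,5-dihydroxy-8,8-dimethoxy-4,10-dimethyl-9-[(3R)-5-methoxy-3-methyl-5-oxopentyl]decalin-4-carboxylate
Product: 14 tert-butyl 5-hydroxy-8,8-dimethoxy-4,10-dimethyl-2-oxo-9-[(3R)-5-methoxy-3-methyl-5-oxopentyl]decalin-4-carboxylate
Conditions: Dess–Martin periodinane, NaHCO3, CH2Cl2, rt
Reagents that add atoms: none
Why: Dess–Martin oxidation of the secondary C2 carbinol makes both epimers converge on one ketone, while the tertiary C5 alcohol cannot be oxidised.

Step 10
Reactants: 14 tert-butyl 5-hydroxy-8,8-dimethoxy-4,10-dimethyl-2-oxo-9-[(3R)-5-methoxy-3-methyl-5-oxopentyl]decalin-4-carboxylate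
Product: 15 tert-butyl 8,8-dimethoxy-4,10-dimethyl-2-oxo-9-[(3R)-5-methoxy-3-methyl-5-oxopentyl]-Δ5(6)-octalin-4-carboxylate
Conditions: SOCl2, pyridine, 0 °C
Reagents that add atoms: none
Why: Dehydration of the tertiary alcohol through its chlorosulfite, where only C6 carries β-hydrogens (C4 and C10 are quaternary), so the C5=C6 alkene is the only possible product and a free cation with methyl shift is avoided in the basic medium.

Step 11
Reactants: 15 tert-butyl 8,8-dimethoxy-4,10-dimethyl-2-oxo-9-[(3R)-5-methoxy-3-methyl-5-oxopentyl]-Δ5(6)-octalin-4-carboxylate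
Product: 16 tert-butyl (2S)-2-hydroxy-8,8-dimethoxy-4,10-dimethyl-9-[(3R)-5-methoxy-3-methyl-5-oxopentyl]-Δ5(6)-octalin-4-carboxylate (equatorial hydroxyl, trans to the C10 methyl)
Conditions: [(η5-Ph4C4CO)2H]Ru2(CO)4(μ-H) (cat.), iPrOH, toluene, 80 °C
Reagents that add atoms: none
Why: Ruthenium-catalysed transfer hydrogenation is reversible (the carbinol is dehydrogenated and re-hydrogenated), so the thermodynamically preferred equatorial C2 alcohol should result, the axial position being 1,3-diaxial to both the C10 methyl and the C4 ester; the neutral conditions leave both esters unchanged.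

Step 12
Reactants: 16 tert-butyl (2S)-2-hydroxy-8,8-dimethoxy-4,10-dimethyl-9-[(3R)-5-methoxy-3-methyl-5-oxopentyl]-Δ5(6)-octalin-4-carboxylate
Product: 17 tert-butyl (2S)-2-(tert-butyldimethylsilyloxy)-8,8-dimethoxy-4,10-dimethyl-9-[(3R)-5-methoxy-3-methyl-5-oxopentyl]-Δ5(6)-octalin-4-carboxylate
Conditions: TBSCl, imidazole, DMF, rt
Reagents that add atoms: tert-butyldimethylsilyl chloride (CC(C)(C)[Si](C)(C)Cl)
Why: Standard silylation of the unhindered secondary alcohol, needed because the later enolate triflation and hydride steps do not tolerate a free hydroxyl.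

Step 13
Reactants: 17 tert-butyl (2S)-2-(tert-butyldimethylsilyloxy)-8,8-dimethoxy-4,10-dimethyl-9-[(3R)-5-methoxy-3-methyl-5-oxopentyl]-Δ5(6)-octalin-4-carboxylate
Product: 19 tert-butyl (2S)-2-(tert-butyldimethylsilyloxy)-4,10-dimethyl-8-oxo-9-[(3R)-5-methoxy-3-methyl-5-oxopentyl]-Δ6(7)-octalin-4-carboxylate (trans ring fusion), via deconjugated enone 18 (not isolated)
Conditions: PPTS, acetone/H2O, rt; then DBU (cat.), CH2Cl2, rt
Reagents that add atoms: water (O)
Why: Mild acid hydrolysis of the dimethyl ketal gives the β,γ-unsaturated ketone and base moves the alkene into conjugation through the dienolate (as in the conversion of steroidal Δ5 3-ketals into Δ4 3-ketones), the reversible γ-protonation at C5 leading to the more stable trans ring fusion with hydrogen on the face away from the C10 methyl and the axial C4 ester.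

Step 14
Reactants: 19 tert-butyl (2S)-2-(tert-butyldimethylsilyloxy)-4,10-dimethyl-8-oxo-9-[(3R)-5-methoxy-3-methyl-5-oxopentyl]-Δ6(7)-octalin-4-carboxylate
Product: 21 the C7=C8 enol triflate of the C8 ketone (tert-butyl 15-methyl 2-silyloxy-8-triflyloxy-17-norlabd-7-ene-15,19-dioate), via lithium enolate 20 (not isolated)
Conditions: Li[HB(s-Bu)3], THF, −78 °C; then N-(5-chloropyridin-2-yl)bis(trifluoromethanesulfonimide), −78 to 0 °C
Reagents that add atoms: N-(5-chloropyridin-2-yl)bis(trifluoromethanesulfonimide) (O=S(=O)(N(c1ccc(Cl)cn1)S(=O)(=O)C(F)(F)F)C(F)(F)F)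
Why: Conjugate reduction of the enone delivers the enolate regiospecifically towards C7, and its O-triflation fixes the double bond at C7=C8.

Step 15
Reactants: 21 the C7=C8 enol triflate
Product: 22 19-tert-butyl 15-methyl (2S)-2-(tert-butyldimethylsilyloxy)labd-7-ene-15,19-dioate (target skeleton and configuration)
Conditions: MeZnCl, Pd(PPh3)4 (cat.), THF, 50 °C
Reagents that add atoms: methylzinc chloride (C[Zn]Cl)
Why: Negishi cross-coupling of the enol triflate installs the C8 methyl group with retention of the alkene position, and esters and silyl ether are tolerated by the organozinc.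

Step 16
Reactants: 22 19-tert-butyl 15-methyl (2S)-2-(tert-butyldimethylsilyloxy)labd-7-ene-15,19-dioate
Product: 23 (2S)-2-(tert-butyldimethylsilyloxy)labd-7-ene-15,19-diol
Conditions: LiAlH4, THF, 0 °C to reflux; aqueous NaOH work-up
Reagents that add atoms: none
Why: LiAlH4 reduces both esters to primary alcohols, including the hindered axial tert-butyl ester, without touching the silyl ether or the trisubstituted alkene.

Step 17
Reactants: 23 (2S)-2-(tert-butyldimethylsilyloxy)labd-7-ene-15,19-diol
Product: 24 (2S)-2-(tert-butyldimethylsilyloxy)-19-hydroxylabd-7-en-15-oic acid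
Conditions: TEMPO (cat.), PhI(OAc)2, MeCN/H2O, 0 °C to rt
Reagents that add atoms: water (O)
Why: Nitroxyl-mediated oxidation is strongly retarded at the neopentyl, axial C19 carbinol, so the unhindered C15 alcohol should be oxidised selectively through the aldehyde hydrate to the acid.

Step 18
Reactants: 24 (2S)-2-(tert-butyldimethylsilyloxy)-19-hydroxylabd-7-en-15-oic acid
Product: 25 (2S)-19-acetoxy-2-(tert-butyldimethylsilyloxy)labd-7-en-15-oic acid
Conditions: Ac2O, pyridine, DMAP (cat.), CH2Cl2, rt; aq. NaHCO3, then mild acidification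
Reagents that add atoms: acetic anhydride (CC(=O)OC(C)=O)
Why: DMAP-catalysed acetylation of the remaining primary alcohol, the mixed anhydride formed at the acid being hydrolysed during aqueous work-up.

Step 19
Reactants: 25 (2S)-19-acetoxy-2-(tert-butyldimethylsilyloxy)labd-7-en-15-oic acid
Product: 26 (2S,4R,5S,9R,10S,13R)-19-acetoxy-2-hydroxylabd-7-en-15-oic acid (CNP0162900.1)
Conditions: HF·pyridine, pyridine/THF, 0 °C to rt
Reagents that add atoms: none
Why: Fluoride cleaves the silyl ether under buffered conditions that leave the acetate, the acid and the trisubstituted alkene untouched.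

**Compound list**

1 | methyl hydrogen (R)-3-methylglutarate | OC(=O)C[C@@H](C)CC(=O)OC | starting material
2 | methyl (3R)-5-hydroxy-3-methylpentanoate | OCC[C@@H](C)CC(=O)OC | intermediate
3 | methyl (3S)-5-iodo-3-methylpentanoate | ICC[C@@H](C)CC(=O)OC | intermediate
4 | 4,4-dimethoxycyclohexa-2,5-dien-1-one | COC1(OC)C=CC(=O)C=C1 | starting material
5 | bis[(3S)-5-methoxy-3-methyl-5-oxopentyl]zinc | COC(=O)C[C@H](C)CC[Zn]CC[C@@H](C)CC(=O)OC | intermediate
6 | methyl (3R)-5-[(1S)-6,6-dimethoxy-3-oxocyclohex-4-en-1-yl]-3-methylpentanoate | O=C1C=CC(OC)(OC)[C@@H](CC[C@@H](C)CC(=O)OC)C1 | intermediate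
7 | methyl (3R)-5-[(1S)-6,6-dimethoxy-2-methyl-3-oxocyclohex-4-en-1-yl]-3-methylpentanoate (C10 epimers) | O=C1C=CC(OC)(OC)[C@@H](CC[C@@H](C)CC(=O)OC)C1C | intermediate
8 | methyl (3R)-5-[(1S,2S)-6,6-dimethoxy-2-methyl-3-oxo-2-(prop-2-en-1-yl)cyclohex-4-en-1-yl]-3-methylpentanoate | C=CC[C@@]1(C)[C@H](CC[C@@H](C)CC(=O)OC)C(OC)(OC)C=CC1=O | intermediate
9 | methyl (3R)-5-[(1S,2S)-6,6-dimethoxy-2-methyl-3-oxo-2-(prop-2-en-1-yl)cyclohexyl]-3-methylpentanoate | C=CC[C@@]1(C)[C@H](CC[C@@H](C)CC(=O)OC)C(OC)(OC)CCC1=O | intermediate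
10 | methyl (3R)-5-[(1S,2S)-6,6-dimethoxy-2-methyl-3-oxo-2-(2-oxoethyl)cyclohexyl]-3-methylpentanoate | O=CC[C@@]1(C)[C@H](CC[C@@H](C)CC(=O)OC)C(OC)(OC)CCC1=O | intermediate
11 | tert-butyl methacrylate (tert-butyl 2-methylprop-2-enoate) | C=C(C)C(=O)OC(C)(C)C | starting material
12 | diiodosamarium alkoxide/ester enolate of the open C2–C3 adduct | CC(CC(O[Sm](I)I)C[C@@]1(C)[C@H](CC[C@@H](C)CC(=O)OC)C(OC)(OC)CCC1=O)=C(O[Sm](I)I)OC(C)(C)C | intermediate
13 | tert-butyl 2,5-dihydroxy-8,8-dimethoxy-4,10-dimethyl-9-[(3R)-5-methoxy-3-methyl-5-oxopentyl]decalin-4-carboxylate (cis-fused; ester, 5-OH, 10-CH3 cis; C2 epimers) | CC(C)(C)OC(=O)[C@]1(C)CC(O)C[C@@]2(C)[C@H](CC[C@@H](C)CC(=O)OC)C(OC)(OC)CC[C@@]12O | intermediate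
14 | C2 ketone of 13 | CC(C)(C)OC(=O)[C@]1(C)CC(=O)C[C@@]2(C)[C@H](CC[C@@H](C)CC(=O)OC)C(OC)(OC)CC[C@@]12O | intermediate
15 | tert-butyl 8,8-dimethoxy-4,10-dimethyl-2-oxo-9-[(3R)-5-methoxy-3-methyl-5-oxopentyl]-Δ5(6)-octalin-4-carboxylate | CC(C)(C)OC(=O)[C@]1(C)CC(=O)C[C@@]2(C)[C@H](CC[C@@H](C)CC(=O)OC)C(OC)(OC)CC=C12 | intermediate
16 | (2S)-2-hydroxy analogue of 15 (equatorial OH) | CC(C)(C)OC(=O)[C@]1(C)C[C@@H](O)C[C@@]2(C)[C@H](CC[C@@H](C)CC(=O)OC)C(OC)(OC)CC=C12 | intermediate
17 | 2-O-tert-butyldimethylsilyl ether of 16 | CC(C)(C)OC(=O)[C@]1(C)C[C@@H](O[Si](C)(C)C(C)(C)C)C[C@@]2(C)[C@H](CC[C@@H](C)CC(=O)OC)C(OC)(OC)CC=C12 | intermediate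
18 | 8-oxo-Δ5(6) (β,γ-unsaturated) ketone | CC(C)(C)OC(=O)[C@]1(C)C[C@@H](O[Si](C)(C)C(C)(C)C)C[C@@]2(C)[C@H](CC[C@@H](C)CC(=O)OC)C(=O)CC=C12 | intermediate
19 | trans-fused 8-oxo-Δ6(7) enone | CC(C)(C)OC(=O)[C@]1(C)C[C@@H](O[Si](C)(C)C(C)(C)C)C[C@@]2(C)[C@H](CC[C@@H](C)CC(=O)OC)C(=O)C=C[C@H]12 | intermediate
20 | lithium C7=C8 enolate of the saturated C8 ketone | CC(C)(C)OC(=O)[C@]1(C)C[C@@H](O[Si](C)(C)C(C)(C)C)C[C@@]2(C)[C@H](CC[C@@H](C)CC(=O)OC)C(O[Li])=CC[C@H]12 | intermediate
21 | C7=C8 enol triflate | CC(C)(C)OC(=O)[C@]1(C)C[C@@H](O[Si](C)(C)C(C)(C)C)C[C@@]2(C)[C@H](CC[C@@H](C)CC(=O)OC)C(OS(=O)(=O)C(F)(F)F)=CC[C@H]12 | intermediate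
22 | 19-tert-butyl 15-methyl (2S)-2-(tert-butyldimethylsilyloxy)labd-7-ene-15,19-dioate | CC(C)(C)OC(=O)[C@]1(C)C[C@@H](O[Si](C)(C)C(C)(C)C)C[C@@]2(C)[C@H](CC[C@@H](C)CC(=O)OC)C(C)=CC[C@H]12 | intermediate
23 | (2S)-2-(tert-butyldimethylsilyloxy)labd-7-ene-15,19-diol | OC[C@]1(C)C[C@@H](O[Si](C)(C)C(C)(C)C)C[C@@]2(C)[C@H](CC[C@@H](C)CCO)C(C)=CC[C@H]12 | intermediate
24 | (2S)-2-(tert-butyldimethylsilyloxy)-19-hydroxylabd-7-en-15-oic acid | OC[C@]1(C)C[C@@H](O[Si](C)(C)C(C)(C)C)C[C@@]2(C)[C@H](CC[C@@H](C)CC(=O)O)C(C)=CC[C@H]12 | intermediate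
25 | (2S)-19-acetoxy-2-(tert-butyldimethylsilyloxy)labd-7-en-15-oic acid | CC(=O)OC[C@]1(C)C[C@@H](O[Si](C)(C)C(C)(C)C)C[C@@]2(C)[C@H](CC[C@@H](C)CC(=O)O)C(C)=CC[C@H]12 | intermediate
26 | (2S,4R,5S,9R,10S,13R)-19-acetoxy-2-hydroxylabd-7-en-15-oic acid (CNP0162900.1) | CC(=O)OC[C@]1(C)C[C@@H](O)C[C@@]2(C)[C@H](CC[C@@H](C)CC(=O)O)C(C)=CC[C@H]12 | target

**Totals**

Total step count: 19. Longest linear sequence: 19 steps (1 to 26; compounds 4 and 11 enter as purchased partners).

**Steps most likely to fail**

1. Step 8 (bears the label). What may go wrong: the samarium enolate is protonated or fragments by retro-aldol before it closes onto the hindered ketone, the ketyl dimerises, or the facial selectivity at C4 is poor because the chelated transition state is not followed. Fallback with known reactions, setting out from 10 and returning at 13: indium-mediated Barbier allylation of the aldehyde of 10 with tert-butyl 2-(bromomethyl)acrylate in THF/H2O forms C2–C3 and should give the α-methylene γ-hydroxy ester F1. Stoichiometric [(Ph3P)CuH]6 in toluene then adds hydride to the methylene carbon (which becomes C18), and the copper enolate closes on the C5 ketone in a reductive aldol cyclisation to give diol 13, which continues with step 9.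

2. Step 13. What may go wrong: the dienolate is re-protonated at C7 (no conjugation) or at C5 from the wrong face (cis ring fusion), or the silyl ether is lost during hydrolysis. Fallback, setting out from 17 and returning at 21: hydrogen-atom-transfer hydrogenation of the C5=C6 alkene of 17 [Mn(dpm)3 (cat.), PhSiH3, t-BuOOH, iPrOH], in which the tertiary C5 radical should take up hydrogen on the face away from the C10 methyl and the axial ester, gives the trans-fused saturated ketal F2. PPTS in wet acetone gives the saturated C8 ketone F3. KN(SiMe3)2 at −78 °C removes the less hindered C7 proton, and triflation with the reagent of step 14 gives enol triflate 21, so that step 14 is skipped.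

3. Step 17. What may go wrong: site selectivity is lost and the C19 carbinol is oxidised together with the C15 carbinol. Fallback, setting out from 22 and returning at 24: the two carboxyl groups are told apart by their ester type. TMSOTf/2,6-lutidine followed by water cleaves only the tert-butyl ester to the C19 carboxylic acid F4. Oxalyl chloride with catalytic DMF gives the acid chloride F5, and NaBH4 reduces it to the C19 alcohol with the methyl ester intact, F6. LiOH in THF/MeOH/H2O then hydrolyses the methyl ester and gives 24.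

**Further compounds**

F1 | step 8 | tert-butyl 4-hydroxy-2-methylidene-5-[(1S,2S)-3,3-dimethoxy-1-methyl-6-oxo-2-((3R)-5-methoxy-3-methyl-5-oxopentyl)cyclohexyl]pentanoate (C2 epimers) | C=C(CC(O)C[C@@]1(C)[C@H](CC[C@@H](C)CC(=O)OC)C(OC)(OC)CCC1=O)C(=O)OC(C)(C)C
F2 | step 13 | trans-fused saturated 8,8-dimethyl ketal (5,6-dihydro derivative of 17) | CC(C)(C)OC(=O)[C@]1(C)C[C@@H](O[Si](C)(C)C(C)(C)C)C[C@@]2(C)[C@H](CC[C@@H](C)CC(=O)OC)C(OC)(OC)CC[C@H]12
F3 | step 13 | trans-fused saturated C8 ketone | CC(C)(C)OC(=O)[C@]1(C)C[C@@H](O[Si](C)(C)C(C)(C)C)C[C@@]2(C)[C@H](CC[C@@H](C)CC(=O)OC)C(=O)CC[C@H]12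
F4 | step 17 | (2S)-2-(tert-butyldimethylsilyloxy)-15-methoxy-15-oxolabd-7-en-19-oic acid | OC(=O)[C@]1(C)C[C@@H](O[Si](C)(C)C(C)(C)C)C[C@@]2(C)[C@H](CC[C@@H](C)CC(=O)OC)C(C)=CC[C@H]12
F5 | step 17 | the C19 acid chloride of F4 | ClC(=O)[C@]1(C)C[C@@H](O[Si](C)(C)C(C)(C)C)C[C@@]2(C)[C@H](CC[C@@H](C)CC(=O)OC)C(C)=CC[C@H]12
F6 | step 17 | methyl (2S)-2-(tert-butyldimethylsilyloxy)-19-hydroxylabd-7-en-15-oate | OC[C@]1(C)C[C@@H](O[Si](C)(C)C(C)(C)C)C[C@@]2(C)[C@H](CC[C@@H](C)CC(=O)OC)C(C)=CC[C@H]12
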